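Read at 10 h, each flask shows how much turnover has passed through a chain of two catalysts. The free catalyst opens the substrate, the second catalyst binds the open intermediate, and the reagent releases that complex as target, which the free catalyst can turn into isomer.

- south-east: substrate 20 mM; reagent 22.0 mM; free catalyst 0.18 mM; second catalyst 0.20 mM; temperature 25 °C; time 10 h
- west: substrate 20 mM; reagent 22.0 mM; free catalyst 0.18 mM; second catalyst 0.20 mM; temperature 45 °C; time 10 h

    substrate + free catalyst ⇌ free catalyst + open intermediate (K1 = 2.0, k1 = 330 M⁻¹ h⁻¹, Ea1 = 68.0 kJ mol⁻¹, ΔH1 = −21.0 kJ mol⁻¹)
    second catalyst + open intermediate ⇌ catalyst intermediate (K2 = 1800 M⁻¹, k2 = 1600 M⁻¹ h⁻¹, Ea2 = 65.0 kJ mol⁻¹, ΔH2 = 6.00 kJ mol⁻¹)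
    reagent + catalyst intermediate → second catalyst + target (k3 = 110 M⁻¹ h⁻¹, Ea3 = 71.0 kJ mol⁻¹)
    target + free catalyst ⇌ isomer of the product + free catalyst, rate k4*[free catalyst]*[target] forward; the back reaction follows from the equilibrium constant (K4 = 0.52, k4 = 24 M⁻¹ h⁻¹, Ea4 = 64.0 kJ mol⁻¹, ΔH4 = −55.0 kJ mol⁻¹)
    (constants at 25 °C)

- which of the two there is more of at the end, south-east (target / isomer of the product)
- which of the two there is more of at the end, west (target / isomer of the product)
- final target, as a percentage of the substrate charged, in south-east
- final target, as a percentage of the substrate charged, in west

- the list of constants is for 25 °C, to be carried to other temperatures by the activation energies and enthalpies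

I first ranked the given numbers. I defined a ceiling Y: the share of the substrate charged that the reagent step would deliver by the reading time, with the second catalyst standing wholly as catalyst intermediate and the reagent staying at its charge. Y is that step's rate constant times the reagent charge, the second catalyst charge and the time, divided by the substrate charge. An error in any of these passes whole into Y, so they had to be right. The opening and binding constants enter more weakly, through the mean bound share s of the second catalyst. The opening equilibrium weighed little in south-east because the forward half-life of substrate, 12 h, is longer than the reading time. Isomerisation at its forward rate I reckoned to take hardly any of the south-east target.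

In south-east, Y came to 24.2%, the turnover ceiling. At steady state s = I/(I+H), where I is the open intermediate and H, the Michaelis constant of the second catalyst, is 2.07 mM. I replaced the rising curve of I by its mean, taken as half of what the forward opening step would have produced by then: 4.48 mM. That gave s = 0.684 and a yield of 16.6%, which I expected to run high because I had counted neither the drain on I nor the fall of the reagent. In west, Y was 146%, above the charge, so it bounded nothing and I gave no figure for west. The isomerisation constant was 0.52 in south-east and 0.129 in west, lower and below one in both, so I expected target to lead in each flask.

The forecast named target with 13% for south-east and target with 61% for west, since at the higher temperature “all the steps run five to six times faster”. Its south-east figure stood below mine.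

The simulation gave 12.8% target against 0.232% isomer in south-east, and 62.2% against 4.59% in west. Target plus isomer in south-east came to 0.538 of Y, below my s. In west at 10.0 h, open intermediate was being made at 0.575 of the rate at which it was used, slower, and it stood at 13.8% of the substrate charged. For west read at 4.0 h, Y is 58.6%, and the fraction of Y read in south-east, carried over to this flask, gives 31.5% for target plus isomer. That flask held 31.2% target and 1.07% isomer.

The numbers of this flask are made up; the flask was simulated.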